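**Plan**

1. Target: 7αH,10αH‑eremophil‑11‑ene‑2α,8α,9α‑triol 9‑[(Z)‑3‑methylpent‑2‑enoate]. Ring A = C1–C5 + C10, ring B = C5–C10, β = face of the C5 methyl. Retrosynthetic cuts: the O9–acyl bond; the C7–isopropenyl bond (back to a 7α,8α‑epoxide and a C7=C8 olefin); C5–C6 and C9–C10 of ring B together with C4–CH3; the C2–O bond back to the C2–isopropenyl bond of carvone.
2. Enabling feature: C10 is a ring‑fusion CH between the quaternary C5 (whose neighbour C4 carries a methyl) and C9, and C8 carries oxygen. Read as a former C10 ketone and a C8 ketone, C4 is β to C10 (cuprate), C5 is α to C10 and C6 is β to C8 (Michael), and C9 is α to C8 and bonds to C10 (aldol). Methyl, the ring A enone and a butenone unit can therefore be joined in one flask.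
3. Forward order: ring A is the ring of (S)‑carvone and ring B is closed in step 1. Then come the trans ring fusion and the C9 oxygen, C–C cleavage of the carvone isopropenyl to the C2 acetate, ketone → C7=C8 olefin → α‑epoxide → isopropenyl opening, and acylation of O9 with the separately made (Z)‑acid chloride.
4. Stereochemistry: C2 comes from (S)‑carvone and is retained in the carbon‑to‑oxygen shift. C4 and C5 are relayed from C2 in step 1. C10 is set by axial protonation trans to the C5 methyl, C9 by oxidant approach anti to the C5 methyl, C7 and C8 by hydroxyl‑directed α‑epoxidation and trans‑diaxial opening, and the Z olefin by syn carbocupration.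

Key step: step 1

Assumption: 3‑(trimethylsilyl)but‑3‑en‑2‑one is taken as a purchasable reagent; otherwise it is made from (1‑bromovinyl)trimethylsilane by lithiation, addition to acetaldehyde and oxidation.

Decalin and octalin names below use the eremophilane numbering given in the plan.

**Step 1**
Reactants: 1 (S)‑(+)‑carvone; 2 3‑(trimethylsilyl)but‑3‑en‑2‑one
Product: 7 2α‑isopropenyl‑4β,5β‑dimethyl‑Δ9(10)‑octal‑8‑one, via lithium enolate 3 (not isolated), via silyl diketone 4 (not isolated), via diketone 5 (not isolated), via ketol 6 (not isolated)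
Conditions: Me2CuLi (from MeLi and CuI), Et2O, −78 → 0 °C; 2, −78 → −20 °C; then KOH, MeOH, 23 → 60 °C, same flask
Reagents that add atoms: lithium dimethylcuprate, [Li+].C[Cu-]C
Why: Me2CuLi delivers methyl to C4 of the enone and so generates the C5=C10 lithium enolate 3 regiospecifically; 3 adds through C5 to the β‑carbon of the α‑silyl enone 2 (C5–C6 bond, the silyl group stabilising the new enolate against polymerisation and proton transfer), and KOH/MeOH then cleaves the C–Si bond, forms the C9 enolate of the methyl ketone, closes it onto the C10 carbonyl (C9–C10 bond) and eliminates water. The closest known reaction type is the Robinson annulation in its conjugate‑addition/α‑silyl vinyl ketone form, which is established for cuprate‑derived enolates of 2‑methylcyclohex‑2‑enones. Ring B is closed by a 6‑(enolendo)‑exo‑trig aldol addition followed by E1cB dehydration. C4 is controlled by the C2 stereocenter (axial methyl transfer anti to the pseudoequatorial isopropenyl group), and C5 by C4 (the acceptor attacks the enolate axially on the α face, anti to the then pseudoaxial C4 methyl, so the two methyls become cis). The step needs C‑alkylation at the more substituted α‑carbon without equilibration of the enolate towards C1; this is secured because the enolate is born at C5 by the conjugate addition itself and is trapped at low temperature before proton exchange.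

**Step 2**
Reactants: 7 2α‑isopropenyl‑4β,5β‑dimethyl‑Δ9(10)‑octal‑8‑one
Product: 9 2α‑isopropenyl‑4β,5β‑dimethyl‑8‑triethylsilyloxy‑10αH‑octal‑8‑ene, via lithium enolate 8 (not isolated)
Conditions: Li, t‑BuOH (1 equiv), NH3/THF, −78 °C; isoprene; NH3 off; Et3SiCl, Et3N, THF, −78 → 0 °C
Reagents that add atoms: chlorotriethylsilane, CC[Si](Cl)(CC)CC
Why: Dissolving‑metal reduction of the enone should protonate C10 axially on the α face (trans to the C5 methyl, as in related 10‑methyloctalones) and leave the C8=C9 lithium enolate regiospecifically, which O‑silylation traps (reductive silylation); the isolated isopropenyl group is not reduced.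

**Step 3**
Reactants: 9 2α‑isopropenyl‑4β,5β‑dimethyl‑8‑triethylsilyloxy‑10αH‑octal‑8‑ene
Product: 11 2α‑isopropenyl‑4β,5β‑dimethyl‑9α‑triethylsilyloxy‑10αH‑decal‑8‑one, via silyloxy epoxide 10 (not isolated)
Conditions: mCPBA (1.05 equiv), CH2Cl2, −20 → 0 °C
Reagents that add atoms: 3‑chloroperbenzoic acid, OOC(=O)c1cccc(Cl)c1
Why: Rubottom oxidation: the silyl enol ether is far more nucleophilic than the 1,1‑disubstituted isopropenyl olefin, the peracid approaches C9 from the α face because β attack is 1,3‑diaxial to the C5 methyl, and 1,4‑silyl migration opens the epoxide to the 9α‑silyloxy ketone (equatorial, also the stable epimer).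

**Step 4**
Reactants: 11 2α‑isopropenyl‑4β,5β‑dimethyl‑9α‑triethylsilyloxy‑10αH‑decal‑8‑one
Product: 14 2α‑acetoxy‑4β,5β‑dimethyl‑9α‑triethylsilyloxy‑10αH‑decal‑8‑one, via methoxy hydroperoxide 12 (not isolated), via peroxyacetate 13 (not isolated)
Conditions: O3, CH2Cl2/MeOH, −78 °C; N2 purge; Ac2O, Et3N, DMAP (cat.), 0 → 23 °C
Reagents that add atoms: ozone, [O-][O+]=O; methanol, CO
Why: Ozonolysis in methanol gives the α‑methoxy hydroperoxide, and its peracetate undergoes Criegee rearrangement with migration of the secondary ring carbon C2 from carbon to oxygen with retention, so the C2–isopropenyl bond is replaced by the 2α‑acetoxy group (the sequence known for carvone itself); the enone is gone at this stage, so the acetate cannot be lost by vinylogous elimination.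

**Step 5**
Reactants: 14 2α‑acetoxy‑4β,5β‑dimethyl‑9α‑triethylsilyloxy‑10αH‑decal‑8‑one
Product: 16 2α‑acetoxy‑4β,5β‑dimethyl‑9α‑triethylsilyloxy‑10αH‑octal‑7‑en‑8‑yl trifluoromethanesulfonate, via potassium enolate 15 (not isolated)
Conditions: KN(SiMe3)2 (1.1 equiv), THF, −78 °C; PhNTf2, −78 → 0 °C
Reagents that add atoms: N‑phenylbis(trifluoromethanesulfonimide), O=S(=O)(N(c1ccccc1)S(=O)(=O)C(F)(F)F)C(F)(F)F
Why: Kinetic deprotonation of the α‑silyloxy ketone should take place at the C7 methylene and not at the hindered, oxygen‑bearing C9 methine or at the less acidic acetate, and O‑triflation of the enolate gives the C7=C8 enol triflate.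

**Step 6**
Reactants: 16 2α‑acetoxy‑4β,5β‑dimethyl‑9α‑triethylsilyloxy‑10αH‑octal‑7‑en‑8‑yl trifluoromethanesulfonate
Product: 17 2α‑acetoxy‑4β,5β‑dimethyl‑9α‑triethylsilyloxy‑10αH‑octal‑7‑ene
Conditions: Pd(OAc)2 (5 mol %), PPh3 (10 mol %), Bu3N, HCO2H, DMF, 60 °C
Reagents that add atoms: none
Why: Palladium‑catalysed formate reduction of an enol triflate (oxidative addition to zerovalent palladium formed in the flask, formate exchange, decarboxylation, reductive elimination) gives the C7=C8 olefin and leaves silyl ether and acetate untouched.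

**Step 7**
Reactants: 17 2α‑acetoxy‑4β,5β‑dimethyl‑9α‑triethylsilyloxy‑10αH‑octal‑7‑ene
Product: 19 4β,5β‑dimethyl‑10αH‑octal‑7‑ene‑2α,9α‑diol, via silyl ether alcohol 18 (not isolated)
Conditions: K2CO3 (0.2 equiv), MeOH, 23 °C; then 1 M HCl, THF, 23 °C
Reagents that add atoms: none
Why: Base‑catalysed transesterification removes the acetate and dilute acid then cleaves the secondary triethylsilyl ether, two standard deprotections that leave the olefin and the allylic alcohol unchanged.

**Step 8**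
Reactants: 19 4β,5β‑dimethyl‑10αH‑octal‑7‑ene‑2α,9α‑diol
Product: 20 7α,8α‑epoxy‑4β,5β‑dimethyl‑10αH‑decalin‑2α,9α‑diol
Conditions: mCPBA (1.2 equiv), CH2Cl2, 0 °C; aq NaHCO3 work‑up
Reagents that add atoms: 3‑chloroperbenzoic acid, OOC(=O)c1cccc(Cl)c1
Why: Henbest epoxidation: the pseudoequatorial allylic 9α‑hydroxyl hydrogen‑bonds the peracid and delivers oxygen to the α face, which is also the face left open by the axial C5 methyl, so the 7α,8α‑epoxide should result.

**Step 9**
Reactants: 20 7α,8α‑epoxy‑4β,5β‑dimethyl‑10αH‑decalin‑2α,9α‑diol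
Product: 21 7αH,10αH‑eremophil‑11‑ene‑2α,8α,9α‑triol
Conditions: CH2=C(CH3)MgBr (6 equiv), CuI (0.3 equiv), THF, −30 → 0 °C; aq NH4Cl
Reagents that add atoms: isopropenylmagnesium bromide, C=C(C)[Mg]Br
Why: Copper‑catalysed Grignard opening of a cyclohexene oxide follows the Fürst–Plattner rule: in the rigid trans‑decalin only attack at C7 from the β face gives the trans‑diaxial product, and C8 is further deactivated by the adjacent C9 alkoxide, so the 7β‑isopropenyl and 8α‑hydroxyl groups are set together (as in the opening of 2α,3α‑epoxy‑5α‑steroids at C2).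

**Step 10**
Reactants: 22 ethyl pent‑2‑ynoate
Product: 24 ethyl (Z)‑3‑methylpent‑2‑enoate, via alkenylcuprate 23 (not isolated)
Conditions: Me2CuLi (from MeLi and CuI), THF, −78 °C; MeOH, −78 °C
Reagents that add atoms: lithium dimethylcuprate, [Li+].C[Cu-]C
Why: Carbocupration of the ynoate is a syn addition, so methyl and copper (then hydrogen) are cis and the ethyl group ends up cis to the ester; protonation at −78 °C prevents isomerisation of the alkenylcopper intermediate.

**Step 11**
Reactants: 24 ethyl (Z)‑3‑methylpent‑2‑enoate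
Product: 25 (Z)‑3‑methylpent‑2‑enoic acid
Conditions: LiOH, THF/MeOH/H2O, 23 °C; then 1 M HCl
Reagents that add atoms: lithium hydroxide, [Li+].[OH-]
Why: Saponification by acyl–oxygen cleavage does not touch the trisubstituted olefin, so the Z geometry is kept.

**Step 12**
Reactants: 25 (Z)‑3‑methylpent‑2‑enoic acid
Product: 26 (Z)‑3‑methylpent‑2‑enoyl chloride
Conditions: 1‑chloro‑N,N,2‑trimethylprop‑1‑en‑1‑amine (1.1 equiv), CH2Cl2, 0 → 23 °C; used as solution
Reagents that add atoms: 1‑chloro‑N,N,2‑trimethylprop‑1‑en‑1‑amine, CC(C)=C(Cl)N(C)C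
Why: The α‑chloroenamine converts the acid into its chloride under neutral conditions, without HCl or amine base, which avoids Z/E isomerisation and vinylketene formation.

**Step 13**
Reactants: 21 7αH,10αH‑eremophil‑11‑ene‑2α,8α,9α‑triol; 26 (Z)‑3‑methylpent‑2‑enoyl chloride
Product: 28 7αH,10αH‑eremophil‑11‑ene‑2α,8α,9α‑triol 9‑[(Z)‑3‑methylpent‑2‑enoate] (target), via stannylene acetal 27 (not isolated)
Conditions: Bu2SnO (1.05 equiv), toluene, reflux, water removed; then 26 (1.05 equiv), toluene, 0 °C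
Reagents that add atoms: none
Why: The cis‑8,9‑diol forms a dibutylstannylene acetal, and acylation of such acetals goes to the equatorial oxygen (O9) in preference to the axial O8 and to the non‑activated C2 hydroxyl; no base is present, so the Z enoate and the position of the acyl group should be preserved.

**Compound list**

1 | (S)‑(+)‑carvone | CC1=CC[C@@H](CC1=O)C(C)=C | starting material
2 | 3‑(trimethylsilyl)but‑3‑en‑2‑one | CC(=O)C(=C)[Si](C)(C)C | starting material
3 | lithium C5=C10 enolate of the methyl adduct (4β‑methyl, 2α‑isopropenyl) | [Li+].[O-]C1=C(C)[C@@H](C)C[C@H](C(C)=C)C1 | intermediate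
4 | α‑silyl 1,5‑diketone Michael adduct (C7 epimers) | CC(=O)C([Si](C)(C)C)C[C@]1(C)[C@@H](C)C[C@H](C(C)=C)CC1=O | intermediate
5 | 2,3‑dimethyl‑2‑(3‑oxobutyl)‑5‑isopropenylcyclohexanone (methyls cis, 3‑methyl and 5‑isopropenyl trans) | CC(=O)CC[C@]1(C)[C@@H](C)C[C@H](C(C)=C)CC1=O | intermediate
6 | ketol, 10‑hydroxy‑8‑ketone aldol adduct (C10 epimers) | O=C1CC[C@]2(C)[C@@H](C)C[C@H](C(C)=C)CC2(O)C1 | intermediate
7 | 2α‑isopropenyl‑4β,5β‑dimethyl‑Δ9(10)‑octal‑8‑one | O=C1CC[C@]2(C)[C@@H](C)C[C@H](C(C)=C)CC2=C1 | intermediate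
8 | lithium C8=C9 enolate, trans‑fused (10α‑H) | C1C[C@]2(C)[C@@H](C)C[C@H](C(C)=C)C[C@H]2C=C1[O-].[Li+] | intermediate
9 | 2α‑isopropenyl‑4β,5β‑dimethyl‑8‑triethylsilyloxy‑10αH‑octal‑8‑ene | C1C[C@]2(C)[C@@H](C)C[C@H](C(C)=C)C[C@H]2C=C1O[Si](CC)(CC)CC | intermediate
10 | 8α,9α‑epoxy‑8β‑triethylsilyloxy derivative of 9 | C1C[C@]2(C)[C@@H](C)C[C@H](C(C)=C)C[C@H]2[C@@H]3O[C@]13O[Si](CC)(CC)CC | intermediate
11 | 2α‑isopropenyl‑4β,5β‑dimethyl‑9α‑triethylsilyloxy‑10αH‑decal‑8‑one | O=C1CC[C@]2(C)[C@@H](C)C[C@H](C(C)=C)C[C@H]2[C@@H]1O[Si](CC)(CC)CC | intermediate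
12 | 2α‑(2‑hydroperoxy‑2‑methoxyprop‑2‑yl) analogue of 11 | O=C1CC[C@]2(C)[C@@H](C)C[C@H](C(C)(OC)OO)C[C@H]2[C@@H]1O[Si](CC)(CC)CC | intermediate
13 | peroxyacetate of 12 | O=C1CC[C@]2(C)[C@@H](C)C[C@H](C(C)(OC)OOC(C)=O)C[C@H]2[C@@H]1O[Si](CC)(CC)CC | intermediate
14 | 2α‑acetoxy‑4β,5β‑dimethyl‑9α‑triethylsilyloxy‑10αH‑decal‑8‑one | O=C1CC[C@]2(C)[C@@H](C)C[C@H](OC(C)=O)C[C@H]2[C@@H]1O[Si](CC)(CC)CC | intermediate
15 | potassium C7=C8 enolate of 14 | [K+].[O-]C1=CC[C@]2(C)[C@@H](C)C[C@H](OC(C)=O)C[C@H]2[C@@H]1O[Si](CC)(CC)CC | intermediate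
16 | 2α‑acetoxy‑4β,5β‑dimethyl‑9α‑triethylsilyloxy‑10αH‑octal‑7‑en‑8‑yl trifluoromethanesulfonate | FC(F)(F)S(=O)(=O)OC1=CC[C@]2(C)[C@@H](C)C[C@H](OC(C)=O)C[C@H]2[C@@H]1O[Si](CC)(CC)CC | intermediate
17 | 2α‑acetoxy‑4β,5β‑dimethyl‑9α‑triethylsilyloxy‑10αH‑octal‑7‑ene | C1=CC[C@]2(C)[C@@H](C)C[C@H](OC(C)=O)C[C@H]2[C@@H]1O[Si](CC)(CC)CC | intermediate
18 | 4β,5β‑dimethyl‑9α‑triethylsilyloxy‑10αH‑octal‑7‑en‑2α‑ol | C1=CC[C@]2(C)[C@@H](C)C[C@H](O)C[C@H]2[C@@H]1O[Si](CC)(CC)CC | intermediate
19 | 4β,5β‑dimethyl‑10αH‑octal‑7‑ene‑2α,9α‑diol | C1=CC[C@]2(C)[C@@H](C)C[C@H](O)C[C@H]2[C@@H]1O | intermediate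
20 | 7α,8α‑epoxy‑4β,5β‑dimethyl‑10αH‑decalin‑2α,9α‑diol | O[C@@H]1[C@@H]2O[C@@H]2C[C@]3(C)[C@@H](C)C[C@H](O)C[C@@H]13 | intermediate
21 | 7αH,10αH‑eremophil‑11‑ene‑2α,8α,9α‑triol | C=C(C)[C@H]1C[C@]2(C)[C@@H](C)C[C@H](O)C[C@H]2[C@H](O)[C@@H]1O | intermediate
22 | ethyl pent‑2‑ynoate | CCC#CC(=O)OCC | starting material
23 | lithium methyl[(E)‑1‑ethoxycarbonyl‑2‑methylbut‑1‑enyl]cuprate | [Li+].CCOC(=O)/C([Cu-]C)=C(/C)CC | intermediate
24 | ethyl (Z)‑3‑methylpent‑2‑enoate | CCOC(=O)/C=C(/C)CC | intermediate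
25 | (Z)‑3‑methylpent‑2‑enoic acid | OC(=O)/C=C(/C)CC | intermediate
26 | (Z)‑3‑methylpent‑2‑enoyl chloride | ClC(=O)/C=C(/C)CC | intermediate
27 | 8,9‑O‑dibutylstannylene acetal of 21 | C=C(C)[C@H]1C[C@]2(C)[C@@H](C)C[C@H](O)C[C@H]2[C@H](O[Sn]3(CCCC)CCCC)[C@@H]1O3 | intermediate
28 | 7αH,10αH‑eremophil‑11‑ene‑2α,8α,9α‑triol 9‑[(Z)‑3‑methylpent‑2‑enoate] | C=C(C)[C@H]1C[C@]2(C)[C@@H](C)C[C@H](O)C[C@H]2[C@H](OC(=O)/C=C(/C)CC)[C@@H]1O | target

**Step count and risks**

Total steps: 13. Longest linear sequence: 10 steps (steps 1–9 and 13); steps 10–12 make the acyl chloride.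

Steps most likely to fail:

Step 9. The nucleophile has to enter C7 axially, syn to the axial C5 methyl. The opening may therefore be slow, and bromide opening or Lewis‑acid rearrangement of the epoxide may compete. Fallback, from 20 back to 21: the smaller, linear LiC≡CH·H2NCH2CH2NH2 in DMSO should open the epoxide in the same trans‑diaxial sense to the 7β‑ethynyl triol F2. Negishi methylalumination of the terminal alkyne (Me3Al, Cp2ZrCl2 cat., CH2Cl2; then water) places methyl on the internal alkyne carbon, and protonolysis of the alkenylalane gives the isopropenyl group of 21.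

Step 13. Regiocontrol of the acylation may be lost (acyl group on O8 or O2, or acyl migration) if ring B leaves the chair because of the syn‑diaxial C5 methyl/C7 isopropenyl pair. Fallback, from 17 to 28, differentiating the hydroxyls by protecting groups instead of by reagent control:
- mCPBA epoxidises 17 on the α face (steric control by the C5 methyl) to the epoxide F3.
- Copper‑catalysed opening with isopropenylmagnesium bromide, followed by K2CO3/MeOH on the crude product to remove the acetate, gives the 9‑O‑silyl triol derivative F4.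
- TBSOTf/2,6‑lutidine gives the bis‑silyl ether F5.
- PPTS/MeOH cleaves only the triethylsilyl ether to the C9 alcohol F6.
- Steglich esterification with acid 25 (diisopropylcarbodiimide, DMAP) gives the ester F7.
- HF·pyridine gives 28.

Step 1. The hindered enolate may add sluggishly, so that proton transfer to the vinyl ketone, oligomerisation of the acceptor or enolate equilibration returns the simple methyl adduct or regioisomers. Fallback, from 1 to 7: Me2CuLi addition to 1 followed by Me3SiCl/Et3N gives the trimethylsilyl enol ether F1. Mukaiyama–Michael addition of F1 to but‑3‑en‑2‑one (TiCl4, CH2Cl2, −78 °C) gives diketone 5, now isolated, and KOH/MeOH closes it to 7.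

**Further compounds**

F1 | step 1 | trimethylsilyl enol ether of the methyl adduct (O‑silyl analogue of 3) | C[Si](C)(C)OC1=C(C)[C@@H](C)C[C@H](C(C)=C)C1
F2 | step 9 | 7β‑ethynyl‑4β,5β‑dimethyl‑10αH‑decalin‑2α,8α,9α‑triol | C#C[C@H]1C[C@]2(C)[C@@H](C)C[C@H](O)C[C@H]2[C@H](O)[C@@H]1O
F3 | step 13 | 2α‑acetoxy‑7α,8α‑epoxy‑4β,5β‑dimethyl‑9α‑triethylsilyloxy‑10αH‑decalin | CC[Si](CC)(CC)O[C@@H]1[C@@H]2O[C@@H]2C[C@]3(C)[C@@H](C)C[C@H](OC(C)=O)C[C@@H]13
F4 | step 13 | 9α‑triethylsilyloxy‑7αH,10αH‑eremophil‑11‑ene‑2α,8α‑diol | C=C(C)[C@H]1C[C@]2(C)[C@@H](C)C[C@H](O)C[C@H]2[C@H](O[Si](CC)(CC)CC)[C@@H]1O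
F5 | step 13 | 2α,8α‑bis(tert‑butyldimethylsilyloxy)‑9α‑triethylsilyloxy‑7αH,10αH‑eremophil‑11‑ene | C=C(C)[C@H]1C[C@]2(C)[C@@H](C)C[C@H](O[Si](C)(C)C(C)(C)C)C[C@H]2[C@H](O[Si](CC)(CC)CC)[C@@H]1O[Si](C)(C)C(C)(C)C
F6 | step 13 | 2α,8α‑bis(tert‑butyldimethylsilyloxy)‑7αH,10αH‑eremophil‑11‑en‑9α‑ol | C=C(C)[C@H]1C[C@]2(C)[C@@H](C)C[C@H](O[Si](C)(C)C(C)(C)C)C[C@H]2[C@H](O)[C@@H]1O[Si](C)(C)C(C)(C)C
F7 | step 13 | 2,8‑bis(tert‑butyldimethylsilyl) ether of 28 | C=C(C)[C@H]1C[C@]2(C)[C@@H](C)C[C@H](O[Si](C)(C)C(C)(C)C)C[C@H]2[C@H](OC(=O)/C=C(/C)CC)[C@@H]1O[Si](C)(C)C(C)(C)C
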